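## The problem

4'''-Hydroxytrianguletin (27) is a kaempferide unit (rings A, C and B: 3,5,7-trihydroxy-4'-methoxyflavone) tied through one methylene carbon from C8 to D1 of a hexasubstituted acylphloroglucinol ring D. Ring D carries OH at D2 and D4, the 3-(4-hydroxyphenyl)propanoyl group (ring E) at D3, CH3 at D5 and OCH3 at D6. There is no stereocentre, so every difficulty is one of position. The diarylmethane joins two phloroglucinol-type rings, and electrophilic benzylation of a 5,7-dihydroxyflavone cannot tell C8 from C6. The CH2–C8 bond therefore has to come from a reaction whose regiochemistry is fixed by connectivity. Ring D needs one methyl ether among three oxygens and two different carbon substituents on the two ring carbons that are equivalent in 2,4,6-trihydroxytoluene. The free phenols and the flavonol enol are prone to oxidation and C-alkylation, the doubly benzylic bridge is acid-labile, and both aryl ketones have enolisable neighbours. All phenols therefore travel as ethers and are freed last under neutral conditions. The enabling feature lies on the C4a=C8a edge of pyranone ring C. Ring A (C5 O, C6 H, C7 OH, C8 CH2) is the enol of a cyclohexadienone whose open form is a cis-hexatriene made of a ketene C7=C8, the ring C bond C8a=C4a and an enol ether C5=C6. A ketene whose α-carbon C8 carries both the pyranone and the ring D benzyl group is exactly what a Wolff shift of that benzyl group delivers, so the bridge bond and ring A can be made in one event on a monocyclic, weakly aromatic 4-pyranone.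

## Retrosynthesis

Flavone numbering is used for rings A and C; ring D is numbered D1 (bridge carbon) to D6 (OCH3). ArD is the protected ring D aryl group 2,4-bis(benzyloxy)-3-[3-(4-benzyloxyphenyl)propanoyl]-6-methoxy-5-methylphenyl.

**Deprotection (27 ⇒ 26 ⇒ 25).** Only four O–benzyl bonds and one O–Si bond are cut. Benzyl ethers are chosen for the phenols that must survive amide bases, amidine base and light. The silyl group sits on O5 because that oxygen is born as a silyl enol ether. The forward steps (fluoride, then hydrogenolysis) must leave two ketones, the flavonol C2=C3 bond and the bridge untouched.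

**Ring A and the bridge (25 ⇒ 22).** The bonds C6–C7 and CH2–C8 are cut together, back through cyclohexadienone 24 and ketene 23 to α-diazo ketone 22. Cutting CH2–C8 alone would be a Friedel–Crafts benzylation with the C6/C8 ambiguity. Cutting ring C instead leaves the bridge unsolved. Precursor 22 is a monocyclic pyranone with two side arms and a finished ring D. The forward reaction must shift the benzyl group to the diazo carbon and close the ring before the ketene is trapped.

**Diazo group and central ketone (22 ⇒ 21 ⇒ 9 + 19).** The C=N2 bond is removed to give ketone 21. The bond between the pyranone 6-CH2 and the ketone carbon is then cut to silyl enol ether 9 and arylacetic acid 19 (activated as imidazolide 20). The cut on the other side of the ketone would need alkylation with a hindered, electron-rich benzyl halide. This cut gives two halves of similar size. The forward reactions must deprotonate only the 6-methyl (so the acetyl is masked first) and transfer the diazo group only to the doubly activated CH2.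

**Pyranone ring C (9 ⇒ 8 ⇒ 5 + 2).** The enol ether comes from acetyl pyranone 8. In 8 the bonds C4–C5 and O1–C6 are cut, a hetero-Diels–Alder disconnection to acylketene 6 (from β-keto ester 5) and enaminone 2, through aminal 7. All five ring substituents arrive with the two partners. Enaminone 2 comes from acetylacetone 1, and 5 from glycolate ester 3 and acid chloride 4. The forward step needs the enaminone carbon, not a heteroatom, to attack the ketene carbon.

**Ring D side arm (19 ⇒ 18 ⇒ 16 ⇒ 15 ⇒ 14).** The CH2CO2H group is traced through aldehyde 18 to the allyl group of 16 (C=C cleavage). The D6 methyl ether is cut to phenol 15. The D1–allyl bond is cut by a Claisen disconnection to allyl ether 14. Direct C-allylation of an acylphloroglucinol risks dearomatisation, whereas the rearrangement has one free ortho position to go to.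

**Ring D core (14 ⇒ 13 ⇒ 12 ⇒ 10 + 11).** Three O–benzyl bonds and the O–allyl bond are cut to tetraphenol 12. The D3–acyl bond is cut to 2,4,6-trihydroxytoluene 10 and acid 11. The two ring CH of 10 are equivalent, so the first acylation fixes all later regiochemistry. The forward steps rely on the acidity order of the phenols: the one para to the ketone first, the chelated ones and ring E last.

## Roads not taken

**Alternative 1: Danheiser benzannulation for ring D.** The cut removes D1–D2, D5–D6 and D2–D3. In the forward sense, heating 3-benzyloxy-2-methylcyclobut-2-enone A1 with the 8-(3-methoxyprop-2-ynyl)flavone A2 should give phenol A3 through ring opening, (2+2) cycloaddition, a second opening and 6π closure.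
- Merits: the key step is an established reaction. The ynol ether polarity fixes the arene substitution, and D2 OH, D4 OBn and D6 OMe are differentiated at birth. The chosen plan needs five steps for the same oxygen pattern.
- Weak points: A3 has hydrogen at D3, so the dihydrochalcone acyl group must still be attached late, on a crowded ring and in competition with the nucleophilic C6–H of ring A. The bridge bond must already exist in A2, so an 8-propargyl flavone has to be made with the C6/C8 question unanswered. The 1-methoxyalkyne is acid- and heat-sensitive.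
- Comparison: this road wins on precedent for its key step. The chosen plan sets against it that the bridge bond and the ring A regiochemistry are decided in the same event, and that ring D arrives complete with its acyl group.

**Alternative 2: carbonylative alkynylation and cyclisation to ring C.** The cut removes C4a–C4, C4–C3 and O1–C2. With PdCl2(PPh3)2, diethylamine and CO, iodophenol A4 and 4-ethynylanisole A5 should give an ortho-hydroxyaryl ynone that closes to flavone A6.
- Merits: three components, known chemistry, and ring B introduced last. The amine base favours six-membered closure over the aurone.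
- Weak points: A6 is a flavone, not a flavonol. The 3-hydroxyl would have to be introduced afterwards, by metalation–oxidation or epoxidation, in the presence of two enolisable ketones and the doubly benzylic bridge. A4 already contains the diarylmethane and an iodinated, fully differentiated phloroglucinol, so the hardest bond is pushed into the substrate synthesis. There, benzylation and iodination each have to choose between two like ring positions.
- Comparison: this road is as good or better in convergence and in the precedent of its key step. The chosen plan carries the 3-oxygen from the first C–C bond and makes the bridge where no positional choice exists.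

**Alternative 3: biomimetic Claisen cyclisation to ring D.** The cut is D3–D4. With Mg(OMe)2 in methanol the C6 enolate of triketo ester A7 should attack the C1 ester and the ring should aromatise to the trihydroxy ring D of A8.
- Merits: it mirrors the biosynthesis. The acyl chain and the methyl group are in place, ring D needs no protecting groups, and later methylation of the only unchelated hydroxyl (D6) is plausible.
- Weak points: A7 is a branched tetracarbonyl chain with many enolisable sites. It can fold by aldol instead of Claisen closure, cyclodehydrate to 4-pyranones, or suffer retro-Claisen cleavage by methoxide. Making A7 needs alkylation with an 8-(halomethyl)flavone, again a regiodefined C8 substituent.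
- Comparison: the cyclisation type is known and fewer protecting-group steps fall on ring D. The chosen plan builds ring D from an aromatic starting material whose symmetry dictates the regiochemistry, and spends its key step on the bridge and ring A instead.

Key step: step 14

## Route

Remark: tert-butyl (benzyloxy)acetate 3 is taken as a purchasable glycolate ester; its ester group matters only in that it leaves thermally as tert-butanol.

Step 1
Reactants: 1 acetylacetone
Product: 2 (E)-4-(dimethylamino)pent-3-en-2-one
Conditions: Me2NH (2 M in THF, 1.5 equiv), 4 Å MS, 25 °C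
Reagents that add atoms: dimethylamine, CNC
Why: Condensation of a secondary amine with a β-diketone gives the vinylogous amide with loss of water; a tertiary enaminone cannot be N-acylated, so its α-carbon is the only nucleophilic site in step 3.

Step 2
Reactants: 3 tert-butyl (benzyloxy)acetate; 4 4-methoxybenzoyl chloride
Product: 5 tert-butyl 2-(benzyloxy)-3-(4-methoxyphenyl)-3-oxopropanoate (racemic)
Conditions: 3 (2.0 equiv), LiN(iPr)2 (2.0 equiv), THF, −78 °C; then 4 (1.0 equiv), −78 → −40 °C; AcOH
Reagents that add atoms: none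
Why: Crossed Claisen acylation of a glycolate ester enolate with an aroyl chloride; the second equivalent of enolate takes up the acidic proton of the β-keto ester, and the racemic stereocentre disappears in step 3.

Step 3
Reactants: 5 tert-butyl 2-(benzyloxy)-3-(4-methoxyphenyl)-3-oxopropanoate; 2 (E)-4-(dimethylamino)pent-3-en-2-one
Product: 8 5-acetyl-3-(benzyloxy)-2-(4-methoxyphenyl)-6-methyl-4H-pyran-4-one, via acylketene 6 (not isolated), via aminal cycloadduct 7 (not isolated)
Conditions: 2 (3 equiv), xylenes, 140 °C, slow N2 stream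
Reagents that add atoms: none
Why: tert-Butyl β-keto esters lose tert-butanol thermally to acylketenes, which add to enamine C=C bonds in a hetero-Diels–Alder (4+2) sense: the enaminone α-carbon bonds to the ketene carbon (C4–C5) and the aroyl oxygen to the aminated carbon (O1–C6). β-Elimination of dimethylamine from 7 gives the 4-pyranone, and the gas stream removes alcohol and amine.

Step 4
Reactants: 8 5-acetyl-3-(benzyloxy)-2-(4-methoxyphenyl)-6-methyl-4H-pyran-4-one
Product: 9 3-(benzyloxy)-5-[1-(tert-butyldimethylsilyloxy)vinyl]-2-(4-methoxyphenyl)-6-methyl-4H-pyran-4-one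
Conditions: TBSOTf (1.3 equiv), Et3N (2.5 equiv), CH2Cl2, −78 → 0 °C; aq. NaHCO3
Reagents that add atoms: tert-butyldimethylsilyl trifluoromethanesulfonate, CC(C)(C)[Si](C)(C)OS(=O)(=O)C(F)(F)F
Why: Soft enolisation of a methyl ketone with a silyl triflate and a tertiary amine gives the 2-silyloxydiene. The isomer with the enol ether on the acetyl arm keeps the pyranone conjugation and should be the stable one, and any silyl group on the pyranone oxygen is lost on bicarbonate work-up.

Step 5
Reactants: 10 2,4,6-trihydroxytoluene; 11 3-(4-hydroxyphenyl)propanoic acid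
Product: 12 3-(4-hydroxyphenyl)-1-(2,4,6-trihydroxy-3-methylphenyl)propan-1-one
Conditions: BF3·OEt2 (neat), 85 °C; then aq. NaOAc
Reagents that add atoms: none
Why: Friedel–Crafts acylation of a phloroglucinol with a free carboxylic acid in BF3·OEt2; the two ring CH of 10 are equivalent, so one ketone forms, and the acyl group deactivates the ring against a second acylation.

Step 6
Reactants: 12 3-(4-hydroxyphenyl)-1-(2,4,6-trihydroxy-3-methylphenyl)propan-1-one
Product: 13 1-[4-(allyloxy)-2,6-dihydroxy-3-methylphenyl]-3-(4-hydroxyphenyl)propan-1-one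
Conditions: allyl bromide (1.05 equiv), K2CO3 (1.1 equiv), acetone, 25 → 56 °C
Reagents that add atoms: allyl bromide, C=CCBr
Why: Williamson etherification under acidity control: the hydroxyl para to the ketone (D6) is the most acidic, the two ortho hydroxyls are hydrogen-bonded to the carbonyl and the ring E phenol is weaker, so one equivalent of weak base should direct the allyl group to O-D6.

Step 7
Reactants: 13 1-[4-(allyloxy)-2,6-dihydroxy-3-methylphenyl]-3-(4-hydroxyphenyl)propan-1-one
Product: 14 1-[4-(allyloxy)-2,6-bis(benzyloxy)-3-methylphenyl]-3-[4-(benzyloxy)phenyl]propan-1-one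
Conditions: BnBr (3.6 equiv), K2CO3 (4 equiv), Bu4NI (cat.), DMF, 70 °C
Reagents that add atoms: benzyl bromide, BrCc1ccccc1
Why: Exhaustive Williamson benzylation in a polar aprotic solvent caps the two chelated hydroxyls and the ring E phenol; DMF favours O- over C-alkylation and the allyl ether is inert.

Step 8
Reactants: 14 1-[4-(allyloxy)-2,6-bis(benzyloxy)-3-methylphenyl]-3-[4-(benzyloxy)phenyl]propan-1-one
Product: 15 1-[3-allyl-2,6-bis(benzyloxy)-4-hydroxy-5-methylphenyl]-3-[4-(benzyloxy)phenyl]propan-1-one
Conditions: PhNEt2, 195 °C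
Reagents that add atoms: none
Why: Aromatic Claisen rearrangement (3,3-sigmatropic shift): one ortho position carries CH3 and the para position carries oxygen, so the allyl group can only settle on the free ortho carbon D1. Tautomerisation returns the D6 phenol, and benzyl aryl ethers tolerate this temperature.

Step 9
Reactants: 15 1-[3-allyl-2,6-bis(benzyloxy)-4-hydroxy-5-methylphenyl]-3-[4-(benzyloxy)phenyl]propan-1-one
Product: 16 1-[3-allyl-2,6-bis(benzyloxy)-4-methoxy-5-methylphenyl]-3-[4-(benzyloxy)phenyl]propan-1-one
Conditions: MeI (2 equiv), K2CO3 (2 equiv), DMF, 40 °C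
Reagents that add atoms: iodomethane, CI
Why: Williamson methylation of the only free hydroxyl places the single methyl ether of ring D at D6 without any choice between positions.

Step 10
Reactants: 16 1-[3-allyl-2,6-bis(benzyloxy)-4-methoxy-5-methylphenyl]-3-[4-(benzyloxy)phenyl]propan-1-one
Product: 18 2-{2,4-bis(benzyloxy)-3-[3-(4-benzyloxyphenyl)propanoyl]-6-methoxy-5-methylphenyl}acetaldehyde, via vicinal diol 17 (not isolated)
Conditions: OsO4 (2 mol %), NaIO4 (4 equiv), 2,6-lutidine, dioxane/H2O (3:1), 25 °C
Reagents that add atoms: osmium tetroxide, O=[Os](=O)(=O)=O (delivers the oxygen and is reoxidised by sodium periodate, [Na+].[O-]I(=O)(=O)=O)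
Why: Lemieux–Johnson oxidation: catalytic dihydroxylation of the terminal alkene and periodate cleavage of the diol; the fully substituted, electron-rich ring D is not attacked as it might be by ozone, and 2,6-lutidine suppresses over-oxidation.

Step 11
Reactants: 18 2-{2,4-bis(benzyloxy)-3-[3-(4-benzyloxyphenyl)propanoyl]-6-methoxy-5-methylphenyl}acetaldehyde
Product: 19 2-{2,4-bis(benzyloxy)-3-[3-(4-benzyloxyphenyl)propanoyl]-6-methoxy-5-methylphenyl}acetic acid
Conditions: NaClO2, NaH2PO4, 2-methyl-2-butene, t-BuOH/H2O, 0 → 25 °C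
Reagents that add atoms: sodium chlorite, [Na+].[O-]Cl=O
Why: Pinnick oxidation of the aldehyde to the acid; the alkene scavenger removes hypochlorous acid before it can chlorinate ring E.

Step 12
Reactants: 19 2-{2,4-bis(benzyloxy)-3-[3-(4-benzyloxyphenyl)propanoyl]-6-methoxy-5-methylphenyl}acetic acid; 9 3-(benzyloxy)-5-[1-(tert-butyldimethylsilyloxy)vinyl]-2-(4-methoxyphenyl)-6-methyl-4H-pyran-4-one
Product: 21 3-(benzyloxy)-5-[1-(tert-butyldimethylsilyloxy)vinyl]-2-(4-methoxyphenyl)-6-(2-oxo-3-ArD-propyl)-4H-pyran-4-one, via acyl imidazolide 20 (not isolated)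
Conditions: 19, CDI (1.05 equiv), THF, 25 °C; 9, LiN(SiMe3)2 (3.2 equiv), THF, −78 °C; add 20, −78 → −40 °C; aq. NH4Cl
Reagents that add atoms: none
Why: Lateral (vinylogous) deprotonation of the 6-methyl of a 4-pyranone gives a dienolate that is C-acylated by an acyl imidazolide in a Claisen-type acylation. The acetyl group is masked as its enol ether, so the 6-methyl is the only acidic site, and the extra base covers the imidazole released and the acidic product.

Step 13
Reactants: 21 3-(benzyloxy)-5-[1-(tert-butyldimethylsilyloxy)vinyl]-2-(4-methoxyphenyl)-6-(2-oxo-3-ArD-propyl)-4H-pyran-4-one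
Product: 22 3-(benzyloxy)-5-[1-(tert-butyldimethylsilyloxy)vinyl]-6-(1-diazo-2-oxo-3-ArD-propyl)-2-(4-methoxyphenyl)-4H-pyran-4-one
Conditions: 4-acetamidobenzenesulfonyl azide (1.2 equiv), DBU (1.5 equiv), MeCN, 0 °C, dark
Reagents that add atoms: 4-acetamidobenzenesulfonyl azide, CC(=O)Nc1ccc(cc1)S(=O)(=O)N=[N+]=[N-]
Why: Regitz diazo transfer to the methylene activated by the ketone and, vinylogously, by the pyranone carbonyl; the other α-methylene sits on a twisted, electron-rich, di-ortho-substituted ring and is only singly activated, and the silyl enol ether tolerates the amidine base.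

Step 14
Reactants: 22 3-(benzyloxy)-5-[1-(tert-butyldimethylsilyloxy)vinyl]-6-(1-diazo-2-oxo-3-ArD-propyl)-2-(4-methoxyphenyl)-4H-pyran-4-one
Product: 25 3-(benzyloxy)-5-(tert-butyldimethylsilyloxy)-7-hydroxy-2-(4-methoxyphenyl)-8-(ArD-methyl)-4H-chromen-4-one, via ketene 23 (not isolated), via cyclohexadienone 24 (not isolated)
Conditions: hν (450 nm LEDs), PhMe (0.003 M), Ar, 20 °C; then 40 °C
Reagents that add atoms: none
Why: Proposed new method: Visible-light excitation of the vinylogous α-diazo ketone 22 expels N2 and the ring D benzyl group shifts from the acyl carbon to the diazo carbon (Wolff rearrangement), which makes the CH2–C8 bond and gives ketene 23 with C7 as the ketene carbon. The closest known reaction types are the photochemical Wolff rearrangement of α-aryl α-diazo ketones with alkyl migration and the dienylketene 6π electrocyclization that ends the Danheiser benzannulation; their union on a pyranone C=C with an enol ether as the third double bond has not been shown. In 23 the ketene C7=C8, the ring C bond C8a=C4a and the silyl enol ether C5=C6 are held cis on the pyranone edge, so thermal disrotatory 6π electrocyclization joins C6 to C7 and closes ring A as cyclohexadienone 24. Enolisation of the C6 methylene of 24 restores the pyranone and gives the aromatic 7-phenol 25, which makes the sequence irreversible; no stereocentre is formed. The step needs rearrangement to win over free-carbene reactions and ring closure to win over ketene trapping. Only the benzyl group sits on the acyl carbon, so only it can shift, and 450 nm light is absorbed by the diazo chromophore but not by the ring D aryl ketone or the flavone product. High dilution in a dry aprotic solvent lets the cis-locked closure outrun addition of water or of the product phenol to the ketene. The 4-pyranone is only weakly aromatic, so lending its C8a=C4a bond costs little and is repaid on tautomerisation.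

Step 15
Reactants: 25 3-(benzyloxy)-5-(tert-butyldimethylsilyloxy)-7-hydroxy-2-(4-methoxyphenyl)-8-(ArD-methyl)-4H-chromen-4-one
Product: 26 3-(benzyloxy)-5,7-dihydroxy-2-(4-methoxyphenyl)-8-(ArD-methyl)-4H-chromen-4-one
Conditions: Bu4NF (1.2 equiv), AcOH (1.2 equiv), THF, 0 °C
Reagents that add atoms: none
Why: Fluoride-induced cleavage of an aryl silyl ether; the acetic acid buffer keeps the medium near neutral so the phloroglucinol-type ring and the bridge are not exposed to base.

Step 16
Reactants: 26 3-(benzyloxy)-5,7-dihydroxy-2-(4-methoxyphenyl)-8-(ArD-methyl)-4H-chromen-4-one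
Product: 27 4'''-hydroxytrianguletin
Conditions: H2 (1 atm), Pd/C (10 wt % Pd), EtOAc/MeOH, 25 °C
Reagents that add atoms: none
Why: Hydrogenolysis of the four benzyl ethers over Pd/C; chelated aryl ketones, the flavonol C2=C3 bond, the methyl ethers and the diarylmethane are expected to survive at ambient pressure and temperature.

## Compound list

1 | acetylacetone | CC(=O)CC(C)=O | starting material
2 | (E)-4-(dimethylamino)pent-3-en-2-one | CC(=O)/C=C(\C)N(C)C | intermediate
3 | tert-butyl (benzyloxy)acetate | CC(C)(C)OC(=O)COCc1ccccc1 | starting material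
4 | 4-methoxybenzoyl chloride | COc1ccc(C(Cl)=O)cc1 | starting material
5 | tert-butyl 2-(benzyloxy)-3-(4-methoxyphenyl)-3-oxopropanoate (racemic) | COc1ccc(cc1)C(=O)C(OCc1ccccc1)C(=O)OC(C)(C)C | intermediate
6 | 2-(benzyloxy)-3-(4-methoxyphenyl)-3-oxoprop-1-en-1-one (acylketene, not isolated) | COc1ccc(cc1)C(=O)C(OCc1ccccc1)=C=O | intermediate
7 | 5-acetyl-3-(benzyloxy)-6-(dimethylamino)-2-(4-methoxyphenyl)-6-methyl-5,6-dihydro-4H-pyran-4-one (racemic, not isolated) | COc1ccc(cc1)C1=C(OCc2ccccc2)C(=O)C(C(C)=O)C(C)(N(C)C)O1 | intermediate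
8 | 5-acetyl-3-(benzyloxy)-2-(4-methoxyphenyl)-6-methyl-4H-pyran-4-one | COc1ccc(-c2oc(C)c(C(C)=O)c(=O)c2OCc2ccccc2)cc1 | intermediate
9 | 3-(benzyloxy)-5-[1-(tert-butyldimethylsilyloxy)vinyl]-2-(4-methoxyphenyl)-6-methyl-4H-pyran-4-one | COc1ccc(-c2oc(C)c(C(=C)O[Si](C)(C)C(C)(C)C)c(=O)c2OCc2ccccc2)cc1 | intermediate
10 | 2,4,6-trihydroxytoluene | Cc1c(O)cc(O)cc1O | starting material
11 | 3-(4-hydroxyphenyl)propanoic acid | OC(=O)CCc1ccc(O)cc1 | starting material
12 | 3-(4-hydroxyphenyl)-1-(2,4,6-trihydroxy-3-methylphenyl)propan-1-one | Cc1c(O)cc(O)c(C(=O)CCc2ccc(O)cc2)c1O | intermediate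
13 | 1-[4-(allyloxy)-2,6-dihydroxy-3-methylphenyl]-3-(4-hydroxyphenyl)propan-1-one | C=CCOc1cc(O)c(C(=O)CCc2ccc(O)cc2)c(O)c1C | intermediate
14 | 1-[4-(allyloxy)-2,6-bis(benzyloxy)-3-methylphenyl]-3-[4-(benzyloxy)phenyl]propan-1-one | C=CCOc1cc(OCc2ccccc2)c(C(=O)CCc2ccc(OCc3ccccc3)cc2)c(OCc2ccccc2)c1C | intermediate
15 | 1-[3-allyl-2,6-bis(benzyloxy)-4-hydroxy-5-methylphenyl]-3-[4-(benzyloxy)phenyl]propan-1-one | C=CCc1c(O)c(C)c(OCc2ccccc2)c(C(=O)CCc2ccc(OCc3ccccc3)cc2)c1OCc1ccccc1 | intermediate
16 | 1-[3-allyl-2,6-bis(benzyloxy)-4-methoxy-5-methylphenyl]-3-[4-(benzyloxy)phenyl]propan-1-one | C=CCc1c(OC)c(C)c(OCc2ccccc2)c(C(=O)CCc2ccc(OCc3ccccc3)cc2)c1OCc1ccccc1 | intermediate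
17 | 1-[2,6-bis(benzyloxy)-3-(2,3-dihydroxypropyl)-4-methoxy-5-methylphenyl]-3-[4-(benzyloxy)phenyl]propan-1-one (racemic, not isolated) | OCC(O)Cc1c(OC)c(C)c(OCc2ccccc2)c(C(=O)CCc2ccc(OCc3ccccc3)cc2)c1OCc1ccccc1 | intermediate
18 | 2-{2,4-bis(benzyloxy)-3-[3-(4-benzyloxyphenyl)propanoyl]-6-methoxy-5-methylphenyl}acetaldehyde | O=CCc1c(OC)c(C)c(OCc2ccccc2)c(C(=O)CCc2ccc(OCc3ccccc3)cc2)c1OCc1ccccc1 | intermediate
19 | 2-{2,4-bis(benzyloxy)-3-[3-(4-benzyloxyphenyl)propanoyl]-6-methoxy-5-methylphenyl}acetic acid | OC(=O)Cc1c(OC)c(C)c(OCc2ccccc2)c(C(=O)CCc2ccc(OCc3ccccc3)cc2)c1OCc1ccccc1 | intermediate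
20 | 1-(1H-imidazol-1-yl)-2-ArD-ethan-1-one (acyl imidazolide of 19, not isolated) | O=C(Cc1c(OC)c(C)c(OCc2ccccc2)c(C(=O)CCc2ccc(OCc3ccccc3)cc2)c1OCc1ccccc1)n1ccnc1 | intermediate
21 | 3-(benzyloxy)-5-[1-(tert-butyldimethylsilyloxy)vinyl]-2-(4-methoxyphenyl)-6-(2-oxo-3-ArD-propyl)-4H-pyran-4-one | COc1ccc(-c2oc(CC(=O)Cc3c(OCc4ccccc4)c(C(=O)CCc4ccc(OCc5ccccc5)cc4)c(OCc4ccccc4)c(C)c3OC)c(C(=C)O[Si](C)(C)C(C)(C)C)c(=O)c2OCc2ccccc2)cc1 | intermediate
22 | 3-(benzyloxy)-5-[1-(tert-butyldimethylsilyloxy)vinyl]-6-(1-diazo-2-oxo-3-ArD-propyl)-2-(4-methoxyphenyl)-4H-pyran-4-one | COc1ccc(-c2oc(C(=[N+]=[N-])C(=O)Cc3c(OCc4ccccc4)c(C(=O)CCc4ccc(OCc5ccccc5)cc4)c(OCc4ccccc4)c(C)c3OC)c(C(=C)O[Si](C)(C)C(C)(C)C)c(=O)c2OCc2ccccc2)cc1 | intermediate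
23 | ketene O=C=C(CH2ArD)(pyranon-6-yl) formed from 22 by Wolff shift (not isolated) | COc1ccc(-c2oc(C(=C=O)Cc3c(OCc4ccccc4)c(C(=O)CCc4ccc(OCc5ccccc5)cc4)c(OCc4ccccc4)c(C)c3OC)c(C(=C)O[Si](C)(C)C(C)(C)C)c(=O)c2OCc2ccccc2)cc1 | intermediate
24 | 3-(benzyloxy)-5-(tert-butyldimethylsilyloxy)-2-(4-methoxyphenyl)-8-(ArD-methyl)-4H-chromene-4,7(6H)-dione (not isolated) | COc1ccc(cc1)C1=C(OCc2ccccc2)C(=O)C2=C(O[Si](C)(C)C(C)(C)C)CC(=O)C(Cc3c(OCc4ccccc4)c(C(=O)CCc4ccc(OCc5ccccc5)cc4)c(OCc4ccccc4)c(C)c3OC)=C2O1 | intermediate
25 | 3-(benzyloxy)-5-(tert-butyldimethylsilyloxy)-7-hydroxy-2-(4-methoxyphenyl)-8-(ArD-methyl)-4H-chromen-4-one | COc1ccc(-c2oc3c(Cc4c(OCc5ccccc5)c(C(=O)CCc5ccc(OCc6ccccc6)cc5)c(OCc5ccccc5)c(C)c4OC)c(O)cc(O[Si](C)(C)C(C)(C)C)c3c(=O)c2OCc2ccccc2)cc1 | intermediate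
26 | 3-(benzyloxy)-5,7-dihydroxy-2-(4-methoxyphenyl)-8-(ArD-methyl)-4H-chromen-4-one | COc1ccc(-c2oc3c(Cc4c(OCc5ccccc5)c(C(=O)CCc5ccc(OCc6ccccc6)cc5)c(OCc5ccccc5)c(C)c4OC)c(O)cc(O)c3c(=O)c2OCc2ccccc2)cc1 | intermediate
27 | 4'''-hydroxytrianguletin: 8-{2,4-dihydroxy-3-[3-(4-hydroxyphenyl)propanoyl]-6-methoxy-5-methylbenzyl}-3,5,7-trihydroxy-2-(4-methoxyphenyl)-4H-chromen-4-one | COc1ccc(-c2oc3c(Cc4c(O)c(C(=O)CCc5ccc(O)cc5)c(O)c(C)c4OC)c(O)cc(O)c3c(=O)c2O)cc1 | target

## Step count and risks

Total: 16 steps. Longest linear sequence: 12 steps (steps 5–16, from 10 and 11 to 27). The pyranone branch (steps 1–4) joins at step 12.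

**Step 14 (key step).** The diazo compound may be lost before rearrangement, either by dark electrocyclisation of the diazo group onto the adjacent silyloxydiene or by the excited state reacting as a free carbene (insertion) instead of shifting the benzyl group. The ketene may also be intercepted by water or by the product phenol before it closes. The cause is a conjugated, crowded diazo ketone whose rearrangement needs the syn conformer. The fallback sets out from 22 and returns at 26, making the same two bonds by known reactions. Irradiation of 22 in methanol/THF traps the ketene as the homologated ester methyl 2-(pyranon-6-yl)-3-ArD-propanoate F1 (Wolff rearrangement with alcohol capture, the Arndt–Eistert mode). Dilute acid hydrolyses the silyl enol ether to the acetyl ester F2. NaOMe in methanol then effects an intramolecular Claisen condensation of the acetyl methyl onto the ester, and the cyclic 1,3-dione enolises to the 5,7-dihydroxyflavone 26.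

**Step 3.** The acylketene may be consumed by the liberated dimethylamine or by dimerisation before it meets the weakly nucleophilic push-pull enaminone, or attack may occur through the enaminone oxygen. The fallback sets out from 5 and returns at 8. Thermolysis of 5 with 2-methoxypropene in a sealed tube gives the acylketene–vinyl ether cycloadduct 3-(benzyloxy)-6-methoxy-2-(4-methoxyphenyl)-6-methyl-5,6-dihydro-4H-pyran-4-one F3, which loses methanol with TsOH to 3-(benzyloxy)-2-(4-methoxyphenyl)-6-methyl-4H-pyran-4-one F4. Iodination of the only ring CH with N-iodosuccinimide and CF3CO2H gives the 5-iodide F5. Stille coupling with tributyl(1-ethoxyvinyl)stannane and PdCl2(PPh3)2 gives the enol ether 3-(benzyloxy)-5-(1-ethoxyvinyl)-2-(4-methoxyphenyl)-6-methyl-4H-pyran-4-one F6, and dilute HCl hydrolyses it to 8.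

**Step 4.** Enolisation may take the wrong direction. The 6-methyl is vinylogous to both carbonyls, so silylation could occur through the extended enolate and leave the acetyl group unmasked or give an isomeric dienol ether. The fallback sets out from 8 and returns at 26; it uses that same acidity and bypasses 9, 21, 22 and 25. The lateral dienolate of 8 (LiN(SiMe3)2, −78 °C) is acylated with imidazolide 20 to the acetyl ketone 5-acetyl-3-(benzyloxy)-2-(4-methoxyphenyl)-6-(2-oxo-3-ArD-propyl)-4H-pyran-4-one F7. Regitz diazo transfer gives the acetyl diazo ketone F8. Irradiation in methanol gives the acetyl ester F2 by Wolff rearrangement with methanol capture, and NaOMe closes ring A to 26 as in the fallback for step 14.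

**Step 12.** The acylation may stall through proton transfer (from imidazole, from the acidic product or from the α-methylene of the imidazolide, which can also collapse to an arylketene), and the silyl group may migrate from oxygen to the lateral carbanion on warming. The fallback sets out from 9 and aldehyde 18 and returns at 21. The lithium dienolate of 9 (one equivalent of LiN(SiMe3)2, −78 °C) adds to 18 in a vinylogous aldol addition to give the β-hydroxy compound 3-(benzyloxy)-5-[1-(tert-butyldimethylsilyloxy)vinyl]-6-(2-hydroxy-3-ArD-propyl)-2-(4-methoxyphenyl)-4H-pyran-4-one F9. Dess–Martin periodinane oxidises it to 21. No acidic product forms in the C–C bond-forming event and step 11 is not needed.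

**Step 13.** Diazo transfer may be incomplete or may stray to the ring D side methylene, and the diene-conjugated diazo product may cyclise during a slow reaction. The fallback sets out from 21 and returns at 22. Deprotonation of 21 with LiN(SiMe3)2 at −78 °C and C-acylation with 2,2,2-trifluoroethyl trifluoroacetate gives the α-trifluoroacetyl ketone F10 at the pyranone-side carbon. Methanesulfonyl azide and Et3N then transfer the diazo group with loss of the trifluoroacetyl group (detrifluoroacetylative diazo transfer). This fixes the site through the enolate and runs fast at low temperature.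

## Further compounds

F1 | step 14 | methyl 2-{3-(benzyloxy)-5-[1-(tert-butyldimethylsilyloxy)vinyl]-2-(4-methoxyphenyl)-4-oxo-4H-pyran-6-yl}-3-ArD-propanoate (racemic) | COc1ccc(-c2oc(C(C(=O)OC)Cc3c(OCc4ccccc4)c(C(=O)CCc4ccc(OCc5ccccc5)cc4)c(OCc4ccccc4)c(C)c3OC)c(C(=C)O[Si](C)(C)C(C)(C)C)c(=O)c2OCc2ccccc2)cc1
F2 | step 14 | methyl 2-[5-acetyl-3-(benzyloxy)-2-(4-methoxyphenyl)-4-oxo-4H-pyran-6-yl]-3-ArD-propanoate (racemic) | COc1ccc(-c2oc(C(C(=O)OC)Cc3c(OCc4ccccc4)c(C(=O)CCc4ccc(OCc5ccccc5)cc4)c(OCc4ccccc4)c(C)c3OC)c(C(C)=O)c(=O)c2OCc2ccccc2)cc1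
F3 | step 3 | 3-(benzyloxy)-6-methoxy-2-(4-methoxyphenyl)-6-methyl-5,6-dihydro-4H-pyran-4-one (racemic) | COc1ccc(cc1)C1=C(OCc2ccccc2)C(=O)CC(C)(OC)O1
F4 | step 3 | 3-(benzyloxy)-2-(4-methoxyphenyl)-6-methyl-4H-pyran-4-one | COc1ccc(-c2oc(C)cc(=O)c2OCc2ccccc2)cc1
F5 | step 3 | 3-(benzyloxy)-5-iodo-2-(4-methoxyphenyl)-6-methyl-4H-pyran-4-one | COc1ccc(-c2oc(C)c(I)c(=O)c2OCc2ccccc2)cc1
F6 | step 3 | 3-(benzyloxy)-5-(1-ethoxyvinyl)-2-(4-methoxyphenyl)-6-methyl-4H-pyran-4-one | COc1ccc(-c2oc(C)c(C(=C)OCC)c(=O)c2OCc2ccccc2)cc1
F7 | step 4 | 5-acetyl-3-(benzyloxy)-2-(4-methoxyphenyl)-6-(2-oxo-3-ArD-propyl)-4H-pyran-4-one | COc1ccc(-c2oc(CC(=O)Cc3c(OCc4ccccc4)c(C(=O)CCc4ccc(OCc5ccccc5)cc4)c(OCc4ccccc4)c(C)c3OC)c(C(C)=O)c(=O)c2OCc2ccccc2)cc1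
F8 | step 4 | 5-acetyl-3-(benzyloxy)-6-(1-diazo-2-oxo-3-ArD-propyl)-2-(4-methoxyphenyl)-4H-pyran-4-one | COc1ccc(-c2oc(C(=[N+]=[N-])C(=O)Cc3c(OCc4ccccc4)c(C(=O)CCc4ccc(OCc5ccccc5)cc4)c(OCc4ccccc4)c(C)c3OC)c(C(C)=O)c(=O)c2OCc2ccccc2)cc1
F9 | step 12 | 3-(benzyloxy)-5-[1-(tert-butyldimethylsilyloxy)vinyl]-6-(2-hydroxy-3-ArD-propyl)-2-(4-methoxyphenyl)-4H-pyran-4-one (racemic) | COc1ccc(-c2oc(CC(O)Cc3c(OCc4ccccc4)c(C(=O)CCc4ccc(OCc5ccccc5)cc4)c(OCc4ccccc4)c(C)c3OC)c(C(=C)O[Si](C)(C)C(C)(C)C)c(=O)c2OCc2ccccc2)cc1
F10 | step 13 | 3-(benzyloxy)-5-[1-(tert-butyldimethylsilyloxy)vinyl]-2-(4-methoxyphenyl)-6-[2-oxo-3-ArD-1-(trifluoroacetyl)propyl]-4H-pyran-4-one (racemic) | COc1ccc(-c2oc(C(C(=O)C(F)(F)F)C(=O)Cc3c(OCc4ccccc4)c(C(=O)CCc4ccc(OCc5ccccc5)cc4)c(OCc4ccccc4)c(C)c3OC)c(C(=C)O[Si](C)(C)C(C)(C)C)c(=O)c2OCc2ccccc2)cc1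
A1 | alternative 1 | 3-(benzyloxy)-2-methylcyclobut-2-en-1-one | CC1=C(OCc2ccccc2)CC1=O
A2 | alternative 1 | 3,5,7-tris(benzyloxy)-2-(4-methoxyphenyl)-8-(3-methoxyprop-2-yn-1-yl)-4H-chromen-4-one | COC#CCc1c(OCc2ccccc2)cc(OCc2ccccc2)c2c(=O)c(OCc3ccccc3)c(-c3ccc(OC)cc3)oc12
A3 | alternative 1 | 3,5,7-tris(benzyloxy)-8-[4-(benzyloxy)-2-hydroxy-6-methoxy-5-methylbenzyl]-2-(4-methoxyphenyl)-4H-chromen-4-one | COc1ccc(-c2oc3c(Cc4c(O)cc(OCc5ccccc5)c(C)c4OC)c(OCc4ccccc4)cc(OCc4ccccc4)c3c(=O)c2OCc2ccccc2)cc1
A4 | alternative 2 | 5-(benzyloxy)-4-iodo-2-(ArD-methyl)benzene-1,3-diol | Oc1c(I)c(OCc2ccccc2)cc(O)c1Cc1c(OCc2ccccc2)c(C(=O)CCc2ccc(OCc3ccccc3)cc2)c(OCc2ccccc2)c(C)c1OC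
A5 | alternative 2 | 4-ethynylanisole | COc1ccc(C#C)cc1
A6 | alternative 2 | 5-(benzyloxy)-7-hydroxy-2-(4-methoxyphenyl)-8-(ArD-methyl)-4H-chromen-4-one | COc1ccc(-c2cc(=O)c3c(OCc7ccccc7)cc(O)c(Cc4c(OCc5ccccc5)c(C(=O)CCc5ccc(OCc6ccccc6)cc5)c(OCc5ccccc5)c(C)c4OC)c3o2)cc1
A7 | alternative 3 | methyl 9-[4-(benzyloxy)phenyl]-2-methyl-3,5,7-trioxo-4-{[3,5,7-tris(benzyloxy)-2-(4-methoxyphenyl)-4-oxo-4H-chromen-8-yl]methyl}nonanoate (mixture of diastereomers) | COC(=O)C(C)C(=O)C(Cc1c(OCc2ccccc2)cc(OCc2ccccc2)c2c(=O)c(OCc3ccccc3)c(-c3ccc(OC)cc3)oc12)C(=O)CC(=O)CCc1ccc(OCc2ccccc2)cc1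
A8 | alternative 3 | 3,5,7-tris(benzyloxy)-8-{3-[3-(4-benzyloxyphenyl)propanoyl]-2,4,6-trihydroxy-5-methylbenzyl}-2-(4-methoxyphenyl)-4H-chromen-4-one | COc1ccc(-c2oc3c(Cc4c(O)c(C(=O)CCc5ccc(OCc6ccccc6)cc5)c(O)c(C)c4O)c(OCc4ccccc4)cc(OCc4ccccc4)c3c(=O)c2OCc2ccccc2)cc1
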